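## The problem

CNP0222710.1 (18) is a (2S)-flavanone: a 7-hydroxychroman-4-one (rings A and C) that carries ring B at C2. Ring B is a 1,3,4,5-tetrasubstituted benzene with an (E)-3-hydroxy-3-methylbut-1-enyl chain at C3', a methoxy group at C4' and a prenyl group at C5'; these three neighbours must be placed without regiochemical doubt. C2 is the only stereocentre, so nothing in the molecule can relay chirality to it and a catalyst or reagent has to set it. C2 is also fragile: it is benzylic, bound to O1 and β to the C4 ketone, so a C3 enolate can expel the O1 phenoxide (retro-oxa-Michael) and the 2'-hydroxychalcone recloses as a racemate. The tertiary alcohol is allylic and styrenyl and ionises with acid. The prenyl alkene rules out hydrogenation, strong electrophiles and unselective oxidants, and the phenol must be masked through the basic steps. The enabling feature is that C3 and C4 become the two ends of an alkene once the C4 ketone is carried as an enol ether. C2 is then an allylic carbon bound to O1 and ring B, which is the branched product of an asymmetric allylic etherification of a ring B cinnamyl unit by the ring A phenol. The C3=C4 bond can then be closed by metathesis between a vinyl group on C2 and a 1-silyloxyvinyl group on C4a.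

## Retrosynthesis

**18 from 17.** No skeletal bond is cut. The C4 ketone and both hydroxyls are released together from the 4-silyloxy-2H-chromene 17. Keeping the ketone masked until the last step means C2 is never β to a carbonyl while bases or silyl triflates are present, and no redox step is needed. The forward step must avoid both a free C3 enolate and acid.

**17 from 16.** The C3=C4 bond is cut by ring-closing metathesis. Cutting O1–C2 instead leads to a chalcone whose asymmetric closure is reversible and poorly controlled. Cutting C4–C4a needs acylation of ring A under acid or with organolithiums. Cutting C2–C1' needs a ring B organometallic and a chromone. The chosen cut leaves the acyclic diene 16 with the stereocentre already in place and costs only ethene. The forward step asks the ruthenium carbene to engage only the two terminal alkenes among four.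

**16 from 15.** Only O–Si bonds are cut. One silyl triflate converts the methyl ketone of 15 into its enol ether and caps the tertiary alcohol, so no separate protection step is spent. The enolisation must stay basic and mild so that the doubly activated allylic aryl ether does not ionise.

**15 from 11 and 13.** The O1–C2 bond is cut, which splits the molecule into the ring B cinnamyl carbonate 11 and the ring A phenol 13, two achiral halves of similar size. An iridium–phosphoramidite catalyst gives the branched ether and the absolute configuration in one step. A palladium catalyst would give the linear ether, and a Mitsunobu reaction would need a preformed chiral alcohol and risks SN2′ attack. The forward step asks for branched selectivity and face selectivity from a chelated, modestly nucleophilic phenoxide.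

**13 from 12.** The 4-hydroxyl of 2,4-dihydroxyacetophenone 12 is silylated; the 2-hydroxyl is hydrogen-bonded to the acetyl group and stays free for the etherification.

**11 from 10, 9 and 8.** The carbonate is the activated form of cinnamyl alcohol 10, which comes from cinnamate 9 by reduction; the C1'–alkene bond of 9 is cut by Horner–Wadsworth–Emmons olefination back to aldehyde 8. The (E)-geometry required by the iridium step is set here.

**8 from 6 and 7.** The C3'–alkenyl bond is cut by a Heck reaction. Commercial 2-methylbut-3-en-2-ol 7 delivers the whole side chain, tertiary alcohol included, onto bromide 6.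

**6 from 5, 4, 2 and 1.** The prenyl group is traced to an allyl group (cross-metathesis of 5), the allyl group to an O-allyl ether (Claisen rearrangement of 2 via dienone 3 to phenol 4, then O-methylation). In 3-bromo-4-hydroxybenzaldehyde 1 the bromine blocks one ortho position, so the rearrangement has one outlet, and the same bromine later serves as the Heck handle.

## Roads not taken

Alternative 1: The cut lies in ring B, which is assembled from a 2-pyrone and an alkyne. Methyl 3-bromocoumalate A2 and the prenyl-bearing ynol ether A3 would undergo an inverse-demand [4+2] cycloaddition, lose CO2, and give methyl 3-bromo-4-methoxy-5-prenylbenzoate A1.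
- Merits: the polarity of the partners fixes all four substituents in one step, the prenyl group arrives intact, and no 190 °C rearrangement or allyl-to-prenyl metathesis is needed. In regiochemical certainty this road is at least as good as the chosen one.
- Weak points: A3 is a sensitive, non-commercial ynol ether and A2 must be made. The ester of A1 needs extra redox steps to reach the aldehyde level of 6. The step builds nothing of ring C and leaves C2 unsolved, so the later half of the chosen plan would still be required.
- Comparison: the chosen plan reaches the equivalent compound 6 in four textbook steps from commercial 1, with the bromine making the Claisen step equally unambiguous.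

Alternative 2: Ring C is cut at O1–C8a and C4–C4a together, so ring A arrives as an aryne. CsF would unmask the aryne from silyl triflate A6; the alkoxide of the (S)-β-hydroxy ester A5 would add at the aryne carbon remote from bromine and the aryl anion would acylate on the ester, giving the 7-allyloxy-5-bromoflavanone A4.
- Merits: two ring bonds form in one convergent step and the ketone appears directly, with no atoms excised. In bond count per step it is better than the chosen plan.
- Weak points: the bromine is there only to steer the aryne and must be removed reductively in the presence of two alkenes, and the allyl ether must be cleaved with zerovalent palladium. A6 is a multi-step building block, and A5 needs its own asymmetric aldol or reduction. The alkoxide of A5 can undergo retro-aldol cleavage or eliminate to the cinnamate. The finished flavanone then sits in basic fluoride, where ring opening threatens C2.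
- Comparison: the chosen plan sets C2 catalytically, never exposes it to base while the ketone is free, and removes only silyl groups at the end.

Alternative 3: Ring C is cut at C2–C3. Rh2(PTTL)4, a divalent rhodium carboxylate used in the handedness appropriate for 2S, would decompose diazoketone A8, and the carbenoid carbon would insert into one enantiotopic hydrogen of the ring B benzylic O–CH2 group, giving the bis-silyl ether A7 with ring C closed and C2 set.
- Merits: it is the shortest road, fully atom-economic, and ring and stereocentre form together. In step count it is better than the chosen plan.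
- Weak points: an acceptor-only carbenoid is unselective. Attack on the adjacent ether oxygen gives an oxonium ylide and, after a [1,2]-shift, a benzofuranone. The prenyl and styrenyl alkenes invite cyclopropanation and ring B invites Buchner addition. Six-membered C–H insertion is the less favoured ring size, and enantiocontrol for such carbenoids is usually moderate.
- Comparison: the chosen plan uses a ruthenium alkylidene, which does not cyclopropanate and touches only terminal alkenes, and takes its enantioselectivity from a reaction class with reliably high selectivity.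

Key step: step 12

Assumption on the chemistry: the (Sa,Sc,Sc) phosphoramidite is taken to give the (S)-branched ether from a cinnamyl carbonate, by analogy with the (Ra,Rc,Rc) ligand giving (R) products with heteroatom nucleophiles; if the sense proves opposite, the antipodal ligand is used with no other change.

In the names below, ArB is the 3-[(1E)-3-hydroxy-3-methylbut-1-en-1-yl]-4-methoxy-5-(3-methylbut-2-en-1-yl)phenyl group of ring B, and ArB(TES) is the same group with the tertiary hydroxyl as its triethylsilyl ether.

## Route

Step 1
Reactants: 1 3-bromo-4-hydroxybenzaldehyde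
Product: 2 4-(allyloxy)-3-bromobenzaldehyde
Conditions: allyl bromide, K2CO3, acetone, reflux
Reagents that add atoms: allyl bromide, C=CCBr
Why: Williamson O-alkylation of an acidic phenol (para-formyl, ortho-bromo); under K2CO3 in acetone only the oxygen is alkylated.

Step 2
Reactants: 2 4-(allyloxy)-3-bromobenzaldehyde
Product: 4 3-allyl-5-bromo-4-hydroxybenzaldehyde, via 6-allyl-2-bromo-4-formylcyclohexa-2,4-dien-1-one 3 (not isolated)
Conditions: N,N-diethylaniline, 190 °C
Reagents that add atoms: none
Why: Aromatic Claisen rearrangement ([3,3]-sigmatropic shift); one ortho position carries bromine and the para position the formyl group, so the allyl group can only reach C5, and dienone 3 tautomerises to the phenol.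

Step 3
Reactants: 4 3-allyl-5-bromo-4-hydroxybenzaldehyde
Product: 5 3-allyl-5-bromo-4-methoxybenzaldehyde
Conditions: MeI, K2CO3, DMF, rt
Reagents that add atoms: iodomethane, CI
Why: Williamson O-methylation; it installs the 4'-methoxy group before any alkene chemistry.

Step 4
Reactants: 5 3-allyl-5-bromo-4-methoxybenzaldehyde
Product: 6 3-bromo-4-methoxy-5-(3-methylbut-2-en-1-yl)benzaldehyde
Conditions: 2-methyl-2-butene (large excess), second-generation Grubbs catalyst RuCl2(=CHPh)(H2IMes)(PCy3) (2 mol%), CH2Cl2, 40 °C, sealed vessel
Reagents that add atoms: 2-methyl-2-butene, CC=C(C)C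
Why: Olefin cross-metathesis of a terminal allylarene with excess 2-methyl-2-butene is the standard allyl-to-prenyl conversion; the excess suppresses homodimerisation, and the aldehyde and aryl bromide are inert to the ruthenium carbene.

Step 5
Reactants: 6 3-bromo-4-methoxy-5-(3-methylbut-2-en-1-yl)benzaldehyde; 7 2-methylbut-3-en-2-ol
Product: 8 3-[(1E)-3-hydroxy-3-methylbut-1-en-1-yl]-4-methoxy-5-(3-methylbut-2-en-1-yl)benzaldehyde
Conditions: Pd(OAc)2 (5 mol%), P(o-tol)3 (10 mol%), Et3N, DMF, 100 °C
Reagents that add atoms: none
Why: Mizoroki–Heck reaction of an aryl bromide with a monosubstituted alkene; the carbinol carbon of 7 has no hydrogen, so β-hydride elimination can only give the (E)-styrenyl alkene, and the trisubstituted prenyl alkene does not compete.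

Step 6
Reactants: 8 ArB-carbaldehyde (name as in step 5)
Product: 9 ethyl (2E)-3-ArB-prop-2-enoate
Conditions: (EtO)2P(O)CH2CO2Et, NaH, THF, 0 °C to rt
Reagents that add atoms: triethyl phosphonoacetate, CCOC(=O)CP(=O)(OCC)OCC
Why: Horner–Wadsworth–Emmons olefination of a non-enolisable aryl aldehyde with a stabilised phosphonate anion gives the (E)-cinnamate; the tertiary alcohol is a spectator.

Step 7
Reactants: 9 ethyl (2E)-3-ArB-prop-2-enoate
Product: 10 (2E)-3-ArB-prop-2-en-1-ol
Conditions: i-Bu2AlH (3.5 equiv), CH2Cl2, −78 °C; aqueous potassium sodium tartrate work-up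
Reagents that add atoms: none
Why: 1,2-reduction of an α,β-unsaturated ester to the allylic alcohol at low temperature; one extra equivalent of hydride is consumed by the tertiary hydroxyl and the alkenes are untouched.

Step 8
Reactants: 10 (2E)-3-ArB-prop-2-en-1-ol
Product: 11 (2E)-3-ArB-prop-2-en-1-yl methyl carbonate
Conditions: ClCO2Me, pyridine, CH2Cl2, 0 °C
Reagents that add atoms: methyl chloroformate, COC(=O)Cl
Why: Chemoselective acylation of the primary allylic alcohol over the hindered tertiary alcohol gives the carbonate leaving group needed for the iridium step.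

Step 9
Reactants: 12 2,4-dihydroxyacetophenone
Product: 13 1-[2-hydroxy-4-(triisopropylsilyloxy)phenyl]ethan-1-one
Conditions: i-Pr3SiCl, imidazole, CH2Cl2, 0 °C to rt
Reagents that add atoms: chlorotriisopropylsilane, CC(C)[Si](Cl)(C(C)C)C(C)C
Why: Selective silylation of the unhindered 4-hydroxyl, since the 2-hydroxyl is tied up in a hydrogen bond to the acetyl group; the triisopropylsilyl ether is chosen because an aryl tert-butyldimethylsilyl ether could be cleaved or transferred by phenoxide and methoxide at 50 °C in step 10.

Step 10
Reactants: 11 (2E)-3-ArB-prop-2-en-1-yl methyl carbonate; 13 1-[2-hydroxy-4-(triisopropylsilyloxy)phenyl]ethan-1-one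
Product: 15 1-{2-[(1S)-1-ArB-prop-2-en-1-yl]oxy-4-(triisopropylsilyloxy)phenyl}ethan-1-one, via lithium 2-acetyl-5-(triisopropylsilyloxy)phenolate 14 (not isolated)
Conditions: 13 (1.5 equiv), LiN(SiMe3)2, THF, 0 °C; then 11, [Ir(cod)Cl]2 (2 mol%), (Sa,Sc,Sc)-O,O'-(1,1'-binaphthyl-2,2'-diyl)-N,N-bis(1-phenylethyl)phosphoramidite (4 mol%, pre-activated with n-PrNH2), THF, 50 °C
Reagents that add atoms: none
Why: Iridium-catalysed asymmetric allylic etherification: the cyclometalated iridium–phosphoramidite π-allyl complex is attacked by the phenoxide at the aryl-bearing terminus, giving the branched ether, and the ligand fixes the face, which sets C2 as S under catalyst control. The tertiary alcohol is not a competent nucleophile under these conditions.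

Step 11
Reactants: 15 1-{2-[(1S)-1-ArB-prop-2-en-1-yl]oxy-4-(triisopropylsilyloxy)phenyl}ethan-1-one
Product: 16 (S)-1-ArB(TES)-prop-2-en-1-yl ether of 2-[1-(triethylsilyloxy)ethenyl]-5-(triisopropylsilyloxy)phenol
Conditions: Et3SiOTf (3 equiv), Et3N (5 equiv), CH2Cl2, −78 to 0 °C
Reagents that add atoms: triethylsilyl trifluoromethanesulfonate, CC[Si](CC)(CC)OS(=O)(=O)C(F)(F)F
Why: Soft enolisation of an aryl methyl ketone (only one enolisable side) gives the silyl enol ether, and the same reagent silylates the tertiary alcohol. Excess amine keeps the medium basic so the allylic benzylic aryl ether does not ionise, and C2 is not involved.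

Step 12
Reactants: 16 (S)-1-ArB(TES)-prop-2-en-1-yl ether of 2-[1-(triethylsilyloxy)ethenyl]-5-(triisopropylsilyloxy)phenol
Product: 17 (2S)-2-ArB(TES)-4-(triethylsilyloxy)-7-(triisopropylsilyloxy)-2H-chromene
Conditions: second-generation Grubbs catalyst RuCl2(=CHPh)(H2IMes)(PCy3) (5–10 mol%), degassed toluene (0.005 M), 60 °C, dark
Reagents that add atoms: none
Why: Ring-closing alkene metathesis. The ruthenium benzylidene exchanges onto the monosubstituted vinyl group on C2, and the new alkylidene (carbene carbon = C3) adds across the 1-silyloxyvinyl group in a [2+2] cycloaddition that joins C3 to C4; cycloreversion releases ethene and the chain-carrying Ru=CH2. The closest known reactions are ring-closing metathesis of silyl enol ethers to cyclic silyl enol ethers and of 2-alkenylphenyl allyl ethers to 2H-chromenes with this catalyst class. Ring C closes as a six-membered ring by intramolecular metathesis of a 1,7-diene, with the new C3=C4 bond inside the ring. No stereocentre is formed; C2, set in step 10, is a spectator. The step needs chemoselectivity among four alkenes: the trisubstituted prenyl alkene and the internal styrenyl alkene beside a quaternary carbon react far more slowly than the vinyl group, neither can reach the carbene through a strain-free ring, and high dilution suppresses intermolecular metathesis. Loading on the enol ether, which would give an inert heteroatom-stabilised carbene, is disfavoured by its 1,1-disubstitution. Moderate temperature and exclusion of light guard against electrocyclic opening of the 2H-chromene, the one process that could erode C2.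

Step 13
Reactants: 17 (2S)-2-ArB(TES)-4-(triethylsilyloxy)-7-(triisopropylsilyloxy)-2H-chromene
Product: 18 (2S)-7-hydroxy-2-ArB-2,3-dihydro-4H-chromen-4-one (CNP0222710.1)
Conditions: Bu4NF (5 equiv), AcOH (5 equiv), THF, 0 °C to rt
Reagents that add atoms: none
Why: Fluoride-induced desilylation of the enol ether, the aryl silyl ether and the tertiary silyl ether in one operation. Acetic acid protonates the C3 enolate as it forms so it cannot expel the O1 phenoxide, which preserves 2S, and the medium is not acidic enough to ionise the tertiary allylic alcohol.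

## Compound list

1 | 3-bromo-4-hydroxybenzaldehyde | O=Cc1ccc(O)c(Br)c1 | starting material
2 | 4-(allyloxy)-3-bromobenzaldehyde | C=CCOc1ccc(C=O)cc1Br | intermediate
3 | 6-allyl-2-bromo-4-formylcyclohexa-2,4-dien-1-one (racemic, formed and consumed in step 2) | O=C1C(Br)=CC(C=O)=CC1CC=C | intermediate
4 | 3-allyl-5-bromo-4-hydroxybenzaldehyde | C=CCc1cc(C=O)cc(Br)c1O | intermediate
5 | 3-allyl-5-bromo-4-methoxybenzaldehyde | C=CCc1cc(C=O)cc(Br)c1OC | intermediate
6 | 3-bromo-4-methoxy-5-(3-methylbut-2-en-1-yl)benzaldehyde | CC(C)=CCc1cc(C=O)cc(Br)c1OC | intermediate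
7 | 2-methylbut-3-en-2-ol | C=CC(C)(C)O | starting material
8 | 3-[(1E)-3-hydroxy-3-methylbut-1-en-1-yl]-4-methoxy-5-(3-methylbut-2-en-1-yl)benzaldehyde | COc1c(/C=C/C(C)(C)O)cc(C=O)cc1CC=C(C)C | intermediate
9 | ethyl (2E)-3-ArB-prop-2-enoate | CCOC(=O)/C=C/c1cc(CC=C(C)C)c(OC)c(/C=C/C(C)(C)O)c1 | intermediate
10 | (2E)-3-ArB-prop-2-en-1-ol | OC/C=C/c1cc(CC=C(C)C)c(OC)c(/C=C/C(C)(C)O)c1 | intermediate
11 | (2E)-3-ArB-prop-2-en-1-yl methyl carbonate | COC(=O)OC/C=C/c1cc(CC=C(C)C)c(OC)c(/C=C/C(C)(C)O)c1 | intermediate
12 | 2,4-dihydroxyacetophenone | CC(=O)c1ccc(O)cc1O | starting material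
13 | 1-[2-hydroxy-4-(triisopropylsilyloxy)phenyl]ethan-1-one | CC(=O)c1ccc(O[Si](C(C)C)(C(C)C)C(C)C)cc1O | intermediate
14 | lithium 2-acetyl-5-(triisopropylsilyloxy)phenolate (formed and consumed in step 10) | CC(=O)c1ccc(O[Si](C(C)C)(C(C)C)C(C)C)cc1[O-].[Li+] | intermediate
15 | 1-{2-[(1S)-1-ArB-prop-2-en-1-yl]oxy-4-(triisopropylsilyloxy)phenyl}ethan-1-one | C=C[C@H](Oc1cc(O[Si](C(C)C)(C(C)C)C(C)C)ccc1C(C)=O)c1cc(CC=C(C)C)c(OC)c(/C=C/C(C)(C)O)c1 | intermediate
16 | (S)-1-ArB(TES)-prop-2-en-1-yl ether of 2-[1-(triethylsilyloxy)ethenyl]-5-(triisopropylsilyloxy)phenol | C=C[C@H](Oc1cc(O[Si](C(C)C)(C(C)C)C(C)C)ccc1C(=C)O[Si](CC)(CC)CC)c1cc(CC=C(C)C)c(OC)c(/C=C/C(C)(C)O[Si](CC)(CC)CC)c1 | intermediate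
17 | (2S)-2-ArB(TES)-4-(triethylsilyloxy)-7-(triisopropylsilyloxy)-2H-chromene | COc1c(/C=C/C(C)(C)O[Si](CC)(CC)CC)cc([C@@H]2C=C(O[Si](CC)(CC)CC)c3ccc(O[Si](C(C)C)(C(C)C)C(C)C)cc3O2)cc1CC=C(C)C | intermediate
18 | (2S)-7-hydroxy-2-{3-[(1E)-3-hydroxy-3-methylbut-1-en-1-yl]-4-methoxy-5-(3-methylbut-2-en-1-yl)phenyl}-2,3-dihydro-4H-chromen-4-one | COc1c(/C=C/C(C)(C)O)cc([C@@H]2CC(=O)c3ccc(O)cc3O2)cc1CC=C(C)C | target

## Step count and least certain steps

Total: 13 steps. Longest linear sequence: 12 steps (steps 1–8 and 10–13, from 1 to 18); step 9 is a one-step side branch.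

**Step 12 (key step).** The [2+2] addition onto the hindered, electron-rich 1-silyloxyvinyl group may be slow. Intermolecular metathesis at the vinyl group and ruthenium hydride double-bond migration in the allylic ether would then take over, and prolonged heating could erode C2 through electrocyclic opening of the 2H-chromene. Fallback (leaves the route at 11, rejoins it at 18): ring C is closed at C4–C4a by anionic acylation, so no enol ether has to enter a metathesis.
- Purchased 4-bromobenzene-1,3-diol F1 is silylated at the unhindered hydroxyl (i-Pr3SiCl, imidazole) to 2-bromo-5-(triisopropylsilyloxy)phenol F2.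
- Its salt, lithium 2-bromo-5-(triisopropylsilyloxy)phenolate F3 (from LiN(SiMe3)2), is coupled with 11 under the iridium conditions of step 10 to the (S)-1-ArB-allyl 2-bromo-5-(triisopropylsilyloxy)phenyl ether F4.
- 9-Borabicyclo[3.3.1]nonane adds only to the vinyl group, giving the B-alkyl borane F5, which NaBO3 oxidises to (S)-3-aryloxy-3-ArB-propan-1-ol F6.
- TEMPO with PhI(OAc)2 in wet MeCN takes this to (S)-3-aryloxy-3-ArB-propanoic acid F7.
- n-BuLi (THF, −78 °C) effects bromine–lithium exchange and the aryllithium closes onto the lithium carboxylate (Parham cyclisation) to give the (2S)-7-(triisopropylsilyloxy)flavanone F8, which Bu4NF/AcOH converts into 18.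

**Step 10.** The chelated ortho-acyl phenoxide is a weak nucleophile and the product ether is doubly activated. Slow substitution would let the catalyst re-ionise the product, eroding the branched-to-linear ratio and the enantiomeric purity, and silyl transfer between phenoxides could intervene. Fallback (leaves at 11, rejoins at 15): the stereocentre is set with a proven oxygen nucleophile and the phenol is introduced afterwards by displacement with inversion.
- KOSiEt3 as a hydroxide equivalent, with [Ir(cod)Cl]2 and the antipodal (Ra,Rc,Rc) ligand, should give the (R)-1-ArB-allyl triethylsilyl ether F9.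
- Bu4NF/AcOH frees (R)-1-ArB-prop-2-en-1-ol F10.
- Mitsunobu reaction with 13 (PPh3, diisopropyl azodicarboxylate, toluene, 0 °C) inverts the carbinol centre and gives 15.
- The weakness of this detour is SN2′ attack in the Mitsunobu step, which is why it is the fallback and not the plan.

**Step 13.** Configurational integrity at C2 could be lost if the C3 enolate released from the enol ether expels the O1 phenoxide before it is protonated, and cleavage of the tertiary silyl ether may be slow in the buffered medium. Fallback (leaves at 17, rejoins at 18): the ketone is released first by protonolysis, so no enolate is formed.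
- AcOH–THF–H2O at 0 °C hydrolyses only the silyl enol ether and gives the (2S)-7-(triisopropylsilyloxy)flavanone tertiary triethylsilyl ether F11.
- The two remaining silyl groups are then removed with Bu4NF/AcOH.

## Further compounds

F1 | step 12 | 4-bromobenzene-1,3-diol (purchased) | Oc1ccc(Br)c(O)c1
F2 | step 12 | 2-bromo-5-(triisopropylsilyloxy)phenol | Oc1cc(O[Si](C(C)C)(C(C)C)C(C)C)ccc1Br
F3 | step 12 | lithium 2-bromo-5-(triisopropylsilyloxy)phenolate | [Li+].[O-]c1cc(O[Si](C(C)C)(C(C)C)C(C)C)ccc1Br
F4 | step 12 | (S)-1-ArB-prop-2-en-1-yl 2-bromo-5-(triisopropylsilyloxy)phenyl ether | C=C[C@H](Oc1cc(O[Si](C(C)C)(C(C)C)C(C)C)ccc1Br)c1cc(CC=C(C)C)c(OC)c(/C=C/C(C)(C)O)c1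
F5 | step 12 | 9-[(3S)-3-aryloxy-3-ArB-propyl]-9-borabicyclo[3.3.1]nonane | C1CC2CCCC(C1)B2CC[C@H](Oc1cc(O[Si](C(C)C)(C(C)C)C(C)C)ccc1Br)c1cc(CC=C(C)C)c(OC)c(/C=C/C(C)(C)O)c1
F6 | step 12 | (3S)-3-[2-bromo-5-(triisopropylsilyloxy)phenoxy]-3-ArB-propan-1-ol | OCC[C@H](Oc1cc(O[Si](C(C)C)(C(C)C)C(C)C)ccc1Br)c1cc(CC=C(C)C)c(OC)c(/C=C/C(C)(C)O)c1
F7 | step 12 | (3S)-3-[2-bromo-5-(triisopropylsilyloxy)phenoxy]-3-ArB-propanoic acid | OC(=O)C[C@H](Oc1cc(O[Si](C(C)C)(C(C)C)C(C)C)ccc1Br)c1cc(CC=C(C)C)c(OC)c(/C=C/C(C)(C)O)c1
F8 | step 12 | (2S)-2-ArB-7-(triisopropylsilyloxy)-2,3-dihydro-4H-chromen-4-one | COc1c(/C=C/C(C)(C)O)cc([C@@H]2CC(=O)c3ccc(O[Si](C(C)C)(C(C)C)C(C)C)cc3O2)cc1CC=C(C)C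
F9 | step 10 | (R)-1-ArB-prop-2-en-1-yl triethylsilyl ether | C=C[C@@H](O[Si](CC)(CC)CC)c1cc(CC=C(C)C)c(OC)c(/C=C/C(C)(C)O)c1
F10 | step 10 | (1R)-1-ArB-prop-2-en-1-ol | C=C[C@@H](O)c1cc(CC=C(C)C)c(OC)c(/C=C/C(C)(C)O)c1
F11 | step 13 | (2S)-2-ArB(TES)-7-(triisopropylsilyloxy)-2,3-dihydro-4H-chromen-4-one | COc1c(/C=C/C(C)(C)O[Si](CC)(CC)CC)cc([C@@H]2CC(=O)c3ccc(O[Si](C(C)C)(C(C)C)C(C)C)cc3O2)cc1CC=C(C)C
A1 | alternative 1 | methyl 3-bromo-4-methoxy-5-(3-methylbut-2-en-1-yl)benzoate | COC(=O)c1cc(Br)c(OC)c(CC=C(C)C)c1
A2 | alternative 1 | methyl 3-bromo-2-oxo-2H-pyran-5-carboxylate (methyl 3-bromocoumalate) | COC(=O)C1=COC(=O)C(Br)=C1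
A3 | alternative 1 | 1-methoxy-5-methylhex-4-en-1-yne | COC#CCC=C(C)C
A4 | alternative 2 | (2S)-7-allyloxy-5-bromo-2-ArB(TES)-2,3-dihydro-4H-chromen-4-one | COc1c(/C=C/C(C)(C)O[Si](CC)(CC)CC)cc([C@@H]2CC(=O)c3c(Br)cc(OCC=C)cc3O2)cc1CC=C(C)C
A5 | alternative 2 | methyl (3S)-3-hydroxy-3-ArB(TES)-propanoate | COC(=O)C[C@H](O)c1cc(CC=C(C)C)c(OC)c(/C=C/C(C)(C)O[Si](CC)(CC)CC)c1
A6 | alternative 2 | 5-(allyloxy)-3-bromo-2-(trimethylsilyl)phenyl trifluoromethanesulfonate | C=CCOc1cc(Br)c([Si](C)(C)C)c(OS(=O)(=O)C(F)(F)F)c1
A7 | alternative 3 | (2S)-7-(tert-butyldimethylsilyloxy)-2-ArB(TES)-2,3-dihydro-4H-chromen-4-one | COc1c(/C=C/C(C)(C)O[Si](CC)(CC)CC)cc([C@@H]2CC(=O)c3ccc(O[Si](C)(C)C(C)(C)C)cc3O2)cc1CC=C(C)C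
A8 | alternative 3 | 2-diazo-1-[2-(ArB(TES)-methoxy)-4-(tert-butyldimethylsilyloxy)phenyl]ethan-1-one | [N-]=[N+]=CC(=O)c1ccc(O[Si](C)(C)C(C)(C)C)cc1OCc1cc(CC=C(C)C)c(OC)c(/C=C/C(C)(C)O[Si](CC)(CC)CC)c1
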